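# Total synthesis of ineupatorolide A by anionic oxy-Cope ring expansion

## Retrosynthetic overview
1. The γ-lactone is closed last by MnO2 oxidative lactonisation of the C8-OH/C12-OH diol. The C9 ester comes from (R)-2-methylbutanoic acid just before that.
2. The C10 carbinol comes from Cram-chelate MeMgBr addition to a C9-hydroxy-C10-ketone. The C9-OH comes from peripheral dihydroxylation of a trans-cyclodecenyl enol ether.
3. Key step: the ten-membered ring comes from an anionic oxy-Cope 6→10 ring expansion of a trans-1,2-dialkenylcyclohexane-1,2-diol mono-MOM ether. It breaks C5–C10, makes C7–C8, and sets C7 and C8 through an E,E-chair.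
4. The Cope substrate comes from two axial acetylide additions, each followed by Red-Al reduction, on an (R)-3-methylcyclohexanone-derived acyloin. One Cu-catalysed conjugate addition sets C4, which relays to C7–C10 through two sacrificial carbinol centres.
5. Ring order: cyclohexane (sacrificial), then cyclodecane, then γ-lactone. RCM and NHK/Barbier macrocyclisation are deliberately avoided.

**Labels (bookkeeping only, not IUPAC):**
- C5 is the ring C=O, C4 is CHMe, C3–C1 are (CH2)3, and C10 is C(OH)Me.
- C9 is CH–O-acyl, C8 is the lactone CH–O, C7 is the ring-fusion CH, and C6 is CH2.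
- C11(=C13H2)–C12(=O) are the remaining lactone carbons.
- The target is 4R,7S,8S,9R,10S,2′R with a trans-fused lactone.

**Assumption:** (R)-2-methylbutanoic acid and both enantiomers of the BINOL/bis(1-phenylethyl)amine phosphoramidite ligand are purchased. PMB = 4-methoxybenzyl.

## Route

**Step 1**
Reactants: 1 cyclohex-2-en-1-one; 2 dimethylzinc
Product: 3 (R)-tert-butyldimethyl[(3-methylcyclohex-1-en-1-yl)oxy]silane
Conditions: Cu(OTf)2 (1 mol %), (R,S,S)-phosphoramidite (2 mol %), Me2Zn, PhMe, −30 °C; then TBSOTf, −30 → 0 °C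
Reagents that add atoms: Me2Zn C[Zn]C; TBSOTf CC(C)(C)[Si](C)(C)OS(=O)(=O)C(F)(F)F
Why: Cu-catalysed asymmetric conjugate addition sets C4 as R (ligand enantiomer chosen by analogy with Et2Zn additions), and silyl trapping of the zinc enolate fixes the enol ether between C10 and C5.

**Step 2**
Reactants: 3
Product: 4 (2S,3R)-2-[(tert-butyldimethylsilyl)oxy]-3-methylcyclohexan-1-one (C10 ketone, C5–OTBS)
Conditions: mCPBA, NaHCO3, CH2Cl2, −20 → 0 °C
Reagents that add atoms: mCPBA O=C(OO)c1cccc(Cl)c1
Why: Rubottom oxidation epoxidises anti to the C4 methyl and silyl migration follows; the C5 configuration is inconsequential because C5 is oxidised in step 8.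

**Step 3**
Reactants: 5 4-methoxybenzyl alcohol; 6 trichloroethylene
Product: 7 1-{[(E)-1,2-dichloroethenyl]oxymethyl}-4-methoxybenzene
Conditions: KH, THF, 0 °C; Cl2C=CHCl, −50 °C → rt
Reagents that add atoms: trichloroethylene ClC=C(Cl)Cl
Why: The alkoxide adds anti to dichloroacetylene formed in situ (the dichlorovinyl-ether route to ynol ethers); no stereocentre is formed.

**Step 4**
Reactants: 4; 7
Product: 8 (1R,2S,3R)-2-(TBSO)-1-[(PMBO)ethynyl]-3-methylcyclohexan-1-ol (10R)
Conditions: 7, n-BuLi (2.2 equiv), THF, −78 → −40 °C; then 4, −78 °C; cold pH 7 quench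
Reagents that add atoms: lithium alkoxyacetylide from 7, [Li]C#COCc1ccc(OC)cc1
Why: In this acetylide 1,2-addition the slim sp nucleophile attacks the Me/OTBS-diequatorial chair axially and the diaxial conformer is blocked by the syn-axial C4-Me, so C9 enters trans to Me (10R).

**Step 5**
Reactants: 8
Product: 9 (1R,2S,3R)-2-(TBSO)-1-[(E)-2-(PMBO)ethenyl]-3-methylcyclohexan-1-ol
Conditions: Red-Al, Et2O, 0 °C → rt; Rochelle-salt work-up
Reagents that add atoms: none
Why: Hydroxyl-directed trans-hydroalumination of the propargylic alcohol gives only the E-enol ether, with Al on the distal carbon so no β-alkoxy elimination occurs.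

**Step 6**
Reactants: 9
Product: 10 O10-MOM ether of 9 (4R,5S,10R)
Conditions: MOMCl, i-Pr2NEt (excess), TBAI, CH2Cl2, 0 → 35 °C
Reagents that add atoms: MOMCl COCCl
Why: Acetal-type O-alkylation of the only free OH under basic conditions protects the acid-labile alkoxyallyl carbinol, and a non-migrating group is needed because a silyl group would shift to the neighbouring alkoxide in step 14.

**Step 7**
Reactants: 10
Product: 11 (1S,2R,6R)-2-(methoxymethoxy)-2-[(E)-2-(PMBO)ethenyl]-6-methylcyclohexan-1-ol
Conditions: TBAF, THF, rt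
Reagents that add atoms: none
Why: Fluoride desilylation leaves the MOM group, PMB group and enol ether untouched.

**Step 8**
Reactants: 11
Product: 12 (2R,6R)-2-(methoxymethoxy)-2-[(E)-2-(PMBO)ethenyl]-6-methylcyclohexan-1-one (C5 ketone)
Conditions: Dess–Martin periodinane, pyridine, CH2Cl2, 0 °C
Reagents that add atoms: none
Why: Buffered Dess–Martin oxidation is non-basic and non-acidic, so C4–H (the only α-H) is not epimerised and the enol ether survives.

**Step 9**
Reactants: 13 2,3-dibromoprop-1-ene; 5
Product: 14 1-{[(2-bromoprop-2-en-1-yl)oxy]methyl}-4-methoxybenzene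
Conditions: NaH, THF/DMF, 0 °C → rt
Reagents that add atoms: PMBOH COc1ccc(CO)cc1
Why: Williamson SN2 occurs at the allylic bromide and the vinyl bromide is inert.

**Step 10**
Reactants: 14; 15 ethynyltrimethylsilane
Product: 16 trimethyl{3-[(PMBO)methyl]but-3-en-1-yn-1-yl}silane
Conditions: PdCl2(PPh3)2, CuI, i-Pr2NH, THF, 45 °C
Reagents that add atoms: TMS-acetylene C#C[Si](C)(C)C
Why: Sonogashira coupling of the 2-bromoalkene builds the C6–C7–C11(=C13)–C12 unit.

**Step 11**
Reactants: 16
Product: 17 1-methoxy-4-{[(2-methylidenebut-3-yn-1-yl)oxy]methyl}benzene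
Conditions: K2CO3, MeOH, rt
Reagents that add atoms: none
Why: Mild protodesilylation frees the terminal alkyne.

**Step 12**
Reactants: 12; 17
Product: 18 (1R,2R,6R)-propargylic alcohol (4R,5R,10R), with C5(OH) bearing C≡C–C(=CH2)CH2OPMB
Conditions: 17, n-BuLi, THF, −78 °C; then 12, −78 → −20 °C
Reagents that add atoms: lithium acetylide of 17, [Li]C#CC(=C)COCc1ccc(OC)cc1
Why: In this acetylide 1,2-addition to a hindered ketone the axial C10 alkenyl group blocks one face, so axial attack anti to it places C6 cis to Me and trans to C9 (5R).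

**Step 13**
Reactants: 18
Product: 19 (1R,2R,6R)-dienol, with both side chains E and trans to each other
Conditions: Red-Al, THF, 0 °C → rt; Rochelle-salt work-up
Reagents that add atoms: none
Why: Hydroxyl-directed trans-hydroalumination of the enynol gives the E-1,3-diene, and the ethers and enol ether are inert.

**Step 14 (key step)**
Reactants: 19
Product: 20 (3S,4S,5Z,10R)-6-(methoxymethoxy)-4-(PMBO)-3-[3-(PMBO)prop-1-en-2-yl]-10-methylcyclodec-5-en-1-one (labels 4R,7S,8S; the C9=C10 olefin is ring-trans, CIP Z)
Conditions: KH, 18-crown-6, THF, 0 °C → rt; pH 7 buffer, −78 °C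
Reagents that add atoms: none
Why: In this anionic oxy-Cope rearrangement, after ring flip both E-alkenyl groups are equatorial and the alkoxide drives a trans-decalin-like chair [3,3] shift with C11 and OPMB pseudo-equatorial, so 5R,10R is transferred into 7S,8S (C7/C8 trans) while C5–C10 breaks to a C5 enolate (no β-leaving group) and a neutral C10 enol ether, with C4 untouched.

**Step 15**
Reactants: 20
Product: 21 (2R,3S,4S,7R)-2-hydroxy-3-(PMBO)-4-[3-(PMBO)prop-1-en-2-yl]-7-methylcyclodecane-1,6-dione (labels 4R,7S,8S,9R)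
Conditions: OsO4 (2 mol %), NMO (1.1 equiv), acetone/H2O, 0 °C
Reagents that add atoms: OsO4 O=[Os](=O)(=O)=O; NMO C[N+]1([O-])CCOCC1; water O
Why: Upjohn dihydroxylation picks the strained, most electron-rich alkene, and because A1,3 strain with OMOM keeps H8 in the alkene plane and the ring shields the inner face, Os adds to the outer face anti to C7 (9R, 8,9-threo) before the C10 hemiketal collapses to the ketone with loss of CH2O/MeOH.

**Step 16**
Reactants: 21; 22 methylmagnesium bromide
Product: 23 (2R,6S,7R,8S,9S)-6,7-dihydroxy-8-(PMBO)-9-[3-(PMBO)prop-1-en-2-yl]-2,6-dimethylcyclodecan-1-one (labels 4R,7S,8S,9R,10S)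
Conditions: MeMgBr (2.5 equiv), THF, −78 °C; NH4Cl
Reagents that add atoms: MeMgBr C[Mg]Br
Why: In this Cram-chelate Grignard addition the C9 magnesium alkoxide forms a five-membered chelate that activates only C10=O (the unchelated, α-branched medium-ring C5 ketone is far slower), and Me attacks anti to C8 to give the 9,10-erythro diol (10S).

**Step 17**
Reactants: 23; 24 (R)-2-methylbutanoic acid
Product: 25 C9 (R)-2-methylbutanoate of 23
Conditions: EDC·HCl, DMAP, CH2Cl2, 0 °C → rt
Reagents that add atoms: (R)-2-methylbutanoic acid CC[C@@H](C)C(=O)O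
Why: Steglich esterification acylates the secondary C9-OH in preference to the tertiary C10-OH, and the 2′R centre is purchased and not enolised under these conditions.

**Step 18**
Reactants: 25
Product: 26 C8-OH/C12-OH diol
Conditions: DDQ (3 equiv), CH2Cl2/pH 7 buffer, 0 °C → rt
Reagents that add atoms: none
Why: Oxidative PMB cleavage removes both PMB ethers in one operation without touching the ester, ketone, tertiary alcohol or alkene.

**Step 19**
Reactants: 26
Product: 27 ineupatorolide A
Conditions: activated MnO2 (excess), CH2Cl2, rt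
Reagents that add atoms: none
Why: In this oxidative lactonisation the allylic C12-OH goes to the enal, C8-OH closes the five-membered lactol (O9 is blocked) and this is oxidised to the α-methylene-γ-lactone, with trans fusion already fixed by C7/C8.

No step goes beyond known reaction types, so no "Proposed new method" tag is used.

## Compound list

| No. | Name | SMILES | Role |
|---|---|---|---|
| 1 | cyclohex-2-en-1-one | O=C1C=CCCC1 | starting material |
| 2 | dimethylzinc | C[Zn]C | starting material |
| 3 | (R)-TBS enol ether | C[C@@H]1CCCC(O[Si](C)(C)C(C)(C)C)=C1 | intermediate |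
| 4 | (2S,3R)-2-(TBSO)-3-methylcyclohexanone | C[C@@H]1CCCC(=O)[C@H]1O[Si](C)(C)C(C)(C)C | intermediate |
| 5 | 4-methoxybenzyl alcohol | COc1ccc(CO)cc1 | starting material |
| 6 | trichloroethylene | ClC=C(Cl)Cl | starting material |
| 7 | PMB (E)-1,2-dichlorovinyl ether | COc1ccc(CO/C(Cl)=C\Cl)cc1 | intermediate |
| 8 | ynol-ether carbinol | C[C@@H]1CCC[C@@](O)(C#COCc2ccc(OC)cc2)[C@H]1O[Si](C)(C)C(C)(C)C | intermediate |
| 9 | E-enol-ether carbinol | C[C@@H]1CCC[C@@](O)(/C=C/OCc2ccc(OC)cc2)[C@H]1O[Si](C)(C)C(C)(C)C | intermediate |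
| 10 | O10-MOM ether | C[C@@H]1CCC[C@@](OCOC)(/C=C/OCc2ccc(OC)cc2)[C@H]1O[Si](C)(C)C(C)(C)C | intermediate |
| 11 | C5 alcohol | C[C@@H]1CCC[C@@](OCOC)(/C=C/OCc2ccc(OC)cc2)[C@H]1O | intermediate |
| 12 | C5 ketone | C[C@@H]1CCC[C@@](OCOC)(/C=C/OCc2ccc(OC)cc2)C1=O | intermediate |
| 13 | 2,3-dibromoprop-1-ene | C=C(Br)CBr | starting material |
| 14 | PMB 2-bromoallyl ether | C=C(Br)COCc1ccc(OC)cc1 | intermediate |
| 15 | ethynyltrimethylsilane | C#C[Si](C)(C)C | starting material |
| 16 | TMS-enyne | C=C(C#C[Si](C)(C)C)COCc1ccc(OC)cc1 | intermediate |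
| 17 | terminal enyne | C#CC(=C)COCc1ccc(OC)cc1 | intermediate |
| 18 | enynyl carbinol (4R,5R,10R) | C[C@@H]1CCC[C@@](OCOC)(/C=C/OCc2ccc(OC)cc2)[C@]1(O)C#CC(=C)COCc3ccc(OC)cc3 | intermediate |
| 19 | Cope substrate (4R,5R,10R; E,E) | C[C@@H]1CCC[C@@](OCOC)(/C=C/OCc2ccc(OC)cc2)[C@]1(O)/C=C/C(=C)COCc3ccc(OC)cc3 | intermediate |
| 20 | cyclodecenone enol ether (4R,7S,8S) | C[C@@H]1CCC/C(OCOC)=C/[C@@H](OCc3ccc(OC)cc3)[C@H](C(=C)COCc2ccc(OC)cc2)CC1=O | intermediate |
| 21 | 9-hydroxy-5,10-dione | C[C@@H]1CCCC(=O)[C@H](O)[C@@H](OCc3ccc(OC)cc3)[C@H](C(=C)COCc2ccc(OC)cc2)CC1=O | intermediate |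
| 22 | methylmagnesium bromide | C[Mg]Br | starting material |
| 23 | 9,10-diol | C[C@@H]1CCC[C@](C)(O)[C@H](O)[C@@H](OCc3ccc(OC)cc3)[C@H](C(=C)COCc2ccc(OC)cc2)CC1=O | intermediate |
| 24 | (R)-2-methylbutanoic acid | CC[C@@H](C)C(=O)O | starting material |
| 25 | C9 ester | C[C@@H]1CCC[C@](C)(O)[C@H](OC(=O)[C@H](C)CC)[C@@H](OCc3ccc(OC)cc3)[C@H](C(=C)COCc2ccc(OC)cc2)CC1=O | intermediate |
| 26 | C8,C12-diol | C[C@@H]1CCC[C@](C)(O)[C@H](OC(=O)[C@H](C)CC)[C@@H](O)[C@H](C(=C)CO)CC1=O | intermediate |
| 27 | ineupatorolide A | C=C1C(=O)O[C@@H]2[C@@H](OC(=O)[C@H](C)CC)[C@@](C)(O)CCC[C@@H](C)C(=O)C[C@@H]12 | target |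

## Step count
- Total steps: 19.
- Longest linear sequence: 15 (steps 1, 2, 4–8, 12–19).

## Three steps most likely to fail

1. **Step 14, oxy-Cope.** The reactive chair carries O5⁻, OMOM and C4-Me axial, and leakage through a boat or a dissociative pathway would erode C7/C8.
   *Fallback:* give up the ring expansion. Ozonolyse enol silane 3 to the C10-acid/C5-aldehyde chain, which keeps C4. Elaborate that chain and close the ring at C7–C8 by intramolecular Barbier/NHK allylation of a C8 aldehyde with a 2-(bromomethyl)acrylate.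

2. **Step 16, methyl addition.** The reaction must select C10 over C5, and the 1,6-diketone can undergo transannular aldol reaction.
   *Fallback:* never make the diketone. Epoxidise enol ether 20 with DMDO and open the epoxy-acetal with AlMe3, which delivers Me syn to the epoxide oxygen as in C-glycoside formation from glycal epoxides. This gives C10(Me)(OMOM)/C9-OH directly with the same 9,10-erythro sense. Remove the MOM group at the end with MgBr2·OEt2/EtSH.

3. **Step 15, C9 oxygenation.** The risks are the face of attack and selectivity over the C11=C13 alkene.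
   *Fallback:* bring O9 in before the ring expansion. Replace the alkoxyacetylide in step 4 with 4-lithio-2,2-dimethyl-1,3-dioxole, so that C8 and C9 arrive as an enediol acetonide. After the Cope rearrangement C9 is an epimerisable α-alkoxy-ketone centre, which is equilibrated to the trans (8,9-threo) acetonide before the chelate-controlled methylation.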